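## Retrosynthetic overview
1. Cut both norbornene bonds (C1–C13′, C3–C11′) by a retro-[4+2]. In the same operation rehydrate the diene C1=C5 bond. The partners are then a bench-stable 5-hydroxyguai-3-ene carbinol and the unprotected 10′-hydroxy-1,10-seco-eudesmanolide. The 2-acetoxy-cyclopentadiene exists only in the flask.
2. Dienophile: the C10′ carbinol comes from an enone plus MeCeCl2, and the enone from allylic oxidation. The cis α-methylene lactone comes from Pd enyne cycloisomerisation of a propiolate. The cyclohexene comes from (R)-citronellal plus methyl vinyl ketone.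
3. Diene precursor: the cyclopentene comes from ring-closing metathesis, and C4/C15 from isopropenyl addition. C14 and C1–C2 come from a cuprate/aldol coupling. The trans lactone comes from conjugate alkynylation and cyclocarbonylation, and C8 from a desymmetrised cycloheptadiene endoperoxide.
4. Ring order, dienophile: cyclohexene, then lactone. Ring order, diene half: seven-membered ring (purchased), then lactone, then cyclopentene. Both norbornene rings form last.

Assumption: the SMILES is taken literally. It is the antipode of the usual 7α-H Inula lactone series, so natural Inula lactones cannot serve as starting materials.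

## Route

Step 1
Reactants: 1 (R)-citronellal; 2 methyl vinyl ketone
Product: 4 (4R)-4-[(2R)-6-methylhept-5-en-2-yl]cyclohex-2-en-1-one, via keto aldehyde 3 (not isolated)
Conditions: (R)-2-[diphenyl(trimethylsilyloxy)methyl]pyrrolidine (5 mol %), ethyl 3,4-dihydroxybenzoate (20 mol %), neat, 4 °C; then aq KOH (0.1 M), n-Bu4NOH (cat.), Et2O–THF, reflux
Reagents that add atoms: none
Why: Enamine-catalysed Michael addition followed by intramolecular aldol condensation (Robinson-type annulation), in which the catalyst shields one enamine face and sets the ring centre as 4R while the side-chain centre is carried over unchanged from 1.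

Step 2
Reactants: 4 (4R)-4-[(2R)-6-methylhept-5-en-2-yl]cyclohex-2-en-1-one
Product: 6 (1S,4R)-4-[(2R)-5-hydroxypentan-2-yl]cyclohex-2-en-1-ol, via enone aldehyde 5 (not isolated)
Conditions: O3, CH2Cl2–MeOH, −78 °C (Sudan red 7B end point); then CeCl3·7H2O, NaBH4, −78 → 0 °C
Reagents that add atoms: ozone [O-][O+]=O
Why: Ozonolysis cleaves only the electron-rich trisubstituted alkene, and the Luche 1,2-reduction delivers hydride axially to the half-chair with a pseudo-equatorial side chain, giving the trans-1,4 (1S) allylic alcohol.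

Step 3
Reactants: 6 (1S,4R)-4-[(2R)-5-hydroxypentan-2-yl]cyclohex-2-en-1-ol
Product: 7 (4R)-4-[(1R,4S)-4-hydroxycyclohex-2-en-1-yl]pentyl acetate
Conditions: AcCl (1.05 equiv), 2,4,6-collidine, CH2Cl2, −78 °C
Reagents that add atoms: acetyl chloride CC(=O)Cl
Why: Kinetically selective acylation, because the unhindered primary hydroxyl is esterified far faster than the secondary allylic one at low temperature and no stereocentre is touched.

Step 4
Reactants: 7 (4R)-4-[(1R,4S)-4-hydroxycyclohex-2-en-1-yl]pentyl acetate; 8 propiolic acid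
Product: 9 (1S,4R)-4-[(2R)-5-acetoxypentan-2-yl]cyclohex-2-en-1-yl propiolate
Conditions: DCC, DMAP (5 mol %), CH2Cl2, −20 → 0 °C
Reagents that add atoms: none
Why: Steglich esterification occurs at oxygen only, so the carbinol configuration is retained.

Step 5
Reactants: 9 (1S,4R)-4-[(2R)-5-acetoxypentan-2-yl]cyclohex-2-en-1-yl propiolate
Product: 10 (4R)-4-[(3aS,7aS)-3-methylidene-2-oxo-2,3,3a,6,7,7a-hexahydro-1-benzofuran-5-yl]pentyl acetate
Conditions: Pd2(dba)3·CHCl3 (2.5 mol %), P(o-tol)3 (10 mol %), AcOH (20 mol %), PhMe, 60 °C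
Reagents that add atoms: none
Why: Trost-type Pd–H enyne cycloisomerisation (formal Alder-ene), in which α-palladation of the ynoate and tether-enforced syn 5-exo insertion give the cis ring fusion (C7′ set from C8′), and the only syn β-hydrogen (C5′–H of the trans series) is eliminated to place the alkene at C5′=C6′.

Step 6
Reactants: 10 (4R)-4-[(3aS,7aS)-3-methylidene-2-oxo-2,3,3a,6,7,7a-hexahydro-1-benzofuran-5-yl]pentyl acetate
Product: 12 (4R)-4-[(3aS,7aS)-3-methylidene-2,6-dioxo-2,3,3a,6,7,7a-hexahydro-1-benzofuran-5-yl]pentyl acetate, via allylic alcohol 11 (not isolated)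
Conditions: SeO2 (0.3 equiv), t-BuOOH (2 equiv), CH2Cl2, 0 °C → rt; aq Na2SO3 wash; crude, Dess–Martin periodinane, NaHCO3, CH2Cl2, 0 °C
Reagents that add atoms: selenium dioxide O=[Se]=O (oxygen carrier); tert-butyl hydroperoxide CC(C)(C)OO
Why: SeO2 allylic oxidation (ene then [2,3]-shift) bonds selenium to the less substituted C6′ and, by the CH2 > CH rule, oxidises the ring CH2 next to the substituted alkene carbon while the electron-poor methylidene is inert, and the Dess–Martin oxidation removes the irrelevant carbinol centre.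

Step 7
Reactants: 12 (4R)-4-[(3aS,7aS)-3-methylidene-2,6-dioxo-2,3,3a,6,7,7a-hexahydro-1-benzofuran-5-yl]pentyl acetate
Product: 13 (4R)-4-[(3aS,6R,7aS)-6-hydroxy-6-methyl-3-methylidene-2-oxo-2,3,3a,6,7,7a-hexahydro-1-benzofuran-5-yl]pentyl acetate
Conditions: MeLi, CeCl3 (anhydrous), THF, −78 °C, 30 min; aq NH4Cl
Reagents that add atoms: methyllithium [Li]C
Why: Imamoto organocerium 1,2-addition is weakly basic and ketone-selective (no β-elimination, lactone or acetate attack), and methyl enters from the convex face opposite the cis-fused lactone so the hydroxyl ends cis to O8′ (6R).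

Step 8
Reactants: 14 cyclohepta-1,3-diene
Product: 16 (R)-4-hydroxycyclohept-2-en-1-one, via endoperoxide 15 (not isolated)
Conditions: O2, tetraphenylporphyrin (0.1 mol %), hν, CH2Cl2, 0 °C; then 9-O-acetylcupreine (10 mol %), CH2Cl2, rt
Reagents that add atoms: dioxygen O=O
Why: Singlet-oxygen [4+2] cycloaddition gives a meso endoperoxide, and an enantioselective Kornblum–DeLaMare rearrangement removes one of the two enantiotopic bridgehead protons to set C8 (the pseudo-enantiomeric cupreidine catalyst is used if the sense of induction proves opposite).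

Step 9
Reactants: 16 (R)-4-hydroxycyclohept-2-en-1-one
Product: 17 (R)-4-(tert-butyldimethylsilyloxy)cyclohept-2-en-1-one
Conditions: TBSCl, imidazole, DMF, rt
Reagents that add atoms: tert-butyldimethylsilyl chloride CC(C)(C)[Si](C)(C)Cl
Why: Standard O-silylation blocks aluminium alkoxide-directed syn delivery in the next step and provides a bulky group that directs anti addition.

Step 10
Reactants: 17 (R)-4-(tert-butyldimethylsilyloxy)cyclohept-2-en-1-one; 18 ethynyltrimethylsilane
Product: 19 (3S,4R)-4-(tert-butyldimethylsilyloxy)-3-[(trimethylsilyl)ethynyl]cycloheptan-1-one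
Conditions: 18, n-BuLi, Et2O, 0 °C; Me2AlCl; then Ni(acac)2 (10 mol %), i-Bu2AlH (10 mol %), 17, Et2O, −5 °C; aq Rochelle salt
Reagents that add atoms: none
Why: Nickel-catalysed conjugate addition of an alkynylalane to an s-trans enone takes place anti to the γ-silyloxy group and so fixes the trans C7/C8 relationship of the later lactone.

Step 11
Reactants: 19 (3S,4R)-4-(tert-butyldimethylsilyloxy)-3-[(trimethylsilyl)ethynyl]cycloheptan-1-one
Product: 21 (5R,6S)-5-(tert-butyldimethylsilyloxy)-6-[(trimethylsilyl)ethynyl]cyclohept-2-en-1-one, via silyl enol ether 20 (not isolated)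
Conditions: LDA, TMSCl, THF, −78 °C; then Pd(OAc)2 (10 mol %), O2 (1 atm), DMSO, rt
Reagents that add atoms: chlorotrimethylsilane C[Si](C)(C)Cl (present in 20 only)
Why: Kinetic deprotonation takes the α-CH2 remote from the branched C7, and the aerobic Saegusa–Ito dehydrogenation with divalent palladium then places the new enone on the C1/C10 side without touching a stereocentre.

Step 12
Reactants: 21 (5R,6S)-5-(tert-butyldimethylsilyloxy)-6-[(trimethylsilyl)ethynyl]cyclohept-2-en-1-one; 22 acrolein
Product: 24 (2R,3R,5R,6S)-5-(tert-butyldimethylsilyloxy)-2-[(1R)-1-hydroxyprop-2-enyl]-3-methyl-6-[(trimethylsilyl)ethynyl]cycloheptan-1-one, via lithium enolate 23 (not isolated)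
Conditions: MeLi (2.2 equiv), CuI (1.1 equiv), Et2O, −78 °C; then 22, −78 °C, 10 min; aq NH4Cl
Reagents that add atoms: methyllithium [Li]C (as Me2CuLi)
Why: Gilman conjugate addition/aldol three-component coupling, in which methyl adds 3,5-trans to the silyloxy group (C10), the enolate reacts anti to the new methyl (C1), and the closed transition state of the ring E-enolate gives the anti aldol, which is the required 2R carbinol.

Step 13
Reactants: 24 (2R,3R,5R,6S)-5-(tert-butyldimethylsilyloxy)-2-[(1R)-1-hydroxyprop-2-enyl]-3-methyl-6-[(trimethylsilyl)ethynyl]cycloheptan-1-one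
Product: 25 (2R,3R,5R,6S)-6-ethynyl-5-hydroxy-2-[(1R)-1-hydroxyprop-2-enyl]-3-methylcycloheptan-1-one
Conditions: n-Bu4NF (2.5 equiv), AcOH (2.5 equiv), THF, 0 °C → rt
Reagents that add atoms: none
Why: Buffered fluoride desilylation removes the O-silyl and C-silyl groups together, and the acetic acid suppresses retro-aldol cleavage and epimerisation.

Step 14
Reactants: 25 (2R,3R,5R,6S)-6-ethynyl-5-hydroxy-2-[(1R)-1-hydroxyprop-2-enyl]-3-methylcycloheptan-1-one
Product: 26 trans-fused α-methylene lactone ketone (7S,8R,10R,1R,2R; guaiane numbering; C5 ketone and C1 1-hydroxyallyl side chain)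
Conditions: PdCl2 (5 mol %), thiourea (10 mol %), CO (1 atm), acetone, 50 °C
Reagents that add atoms: carbon monoxide [C-]#[O+]
Why: Palladium-catalysed cyclocarbonylation of a homopropargylic alcohol converts the trans-2-ethynyl carbinol directly into the trans-fused α-methylene-γ-butyrolactone with both centres retained, and the remote allylic hydroxyl cannot form a five-membered ring.

Step 15
Reactants: 26 trans-fused α-methylene lactone ketone
Product: 28 tertiary carbinol acetate (C5 hydroxy and isopropenyl; C2 acetoxy; C5 epimers inconsequential), via diol 27 (not isolated)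
Conditions: isopropenylmagnesium bromide (3 equiv), CeCl3 (3 equiv), THF, −78 °C; then Ac2O (1.2 equiv), −78 → −20 °C; aq NH4Cl
Reagents that add atoms: isopropenylmagnesium bromide C=C(C)[Mg]Br; acetic anhydride CC(=O)OC(C)=O
Why: Organocerium 1,2-addition prefers the ketone over the lactone and the exocyclic Michael acceptor, only the secondary alkoxide is acetylated in situ (C2 retained), and the new C5 centre is erased in step 17.

Step 16
Reactants: 28 tertiary carbinol acetate
Product: 29 2-acetoxy-5-hydroxyguaia-3,11(13)-dien-12,8-olide (1R,2R,7S,8R,10R; C5 epimers)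
Conditions: second-generation Hoveyda–Grubbs catalyst (5 mol %), CH2Cl2 (5 mM), 40 °C
Reagents that add atoms: none
Why: Ring-closing metathesis of the vinyl and isopropenyl groups gives the trisubstituted cyclopentene, while the electron-poor 1,1-disubstituted lactone methylidene does not take part.

Step 17
Reactants: 29 2-acetoxy-5-hydroxyguaia-3,11(13)-dien-12,8-olide; 13 (4R)-4-[(3aS,6R,7aS)-6-hydroxy-6-methyl-3-methylidene-2-oxo-2,3,3a,6,7,7a-hexahydro-1-benzofuran-5-yl]pentyl acetate
Product: 31 CNP0257312.1 (target), via acetoxy diene 30 (not isolated)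
Conditions: Burgess reagent (1.0 equiv), PhMe, 45 °C, 20 min; then 13 (2.5 equiv), BHT (5 mol %), concentrate to 2 M, 40 °C, 72 h (excess 13 recovered)
Reagents that add atoms: none
Why: Burgess dehydration of the tertiary allylic carbinol releases the labile 2-acetoxy-guaia-1(5),3-diene, which is trapped at once in a biomimetic intermolecular Diels–Alder reaction in which the dienophile adds syn to the acetoxy group and anti to the C10 methyl, through its convex lactone face, with the carbonyl endo, and with the CH2 terminus bonding to the fully substituted C1 (no vicinal quaternary centres), so setting C1, C3 and C11′.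

## Compound list
1 | (R)-citronellal | C[C@H](CCC=C(C)C)CC=O | starting material
2 | methyl vinyl ketone | C=CC(C)=O | starting material
3 | (2R,3R)-3,7-dimethyl-2-(3-oxobutyl)oct-6-enal | O=C[C@H](CCC(C)=O)[C@H](C)CCC=C(C)C | intermediate
4 | (4R)-4-[(2R)-6-methylhept-5-en-2-yl]cyclohex-2-en-1-one | O=C1CC[C@H]([C@H](C)CCC=C(C)C)C=C1 | intermediate
5 | (4R)-4-[(1R)-4-oxocyclohex-2-en-1-yl]pentanal | O=C1CC[C@H]([C@H](C)CCC=O)C=C1 | intermediate
6 | (1S,4R)-4-[(2R)-5-hydroxypentan-2-yl]cyclohex-2-en-1-ol | O[C@H]1CC[C@H]([C@H](C)CCCO)C=C1 | intermediate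
7 | (4R)-4-[(1R,4S)-4-hydroxycyclohex-2-en-1-yl]pentyl acetate | O[C@H]1CC[C@H]([C@H](C)CCCOC(C)=O)C=C1 | intermediate
8 | propiolic acid | C#CC(=O)O | starting material
9 | (1S,4R)-4-[(2R)-5-acetoxypentan-2-yl]cyclohex-2-en-1-yl propiolate | C#CC(=O)O[C@H]1CC[C@H]([C@H](C)CCCOC(C)=O)C=C1 | intermediate
10 | cis-fused α-methylene lactone with C5′=C6′ alkene | C=C1C(=O)O[C@H]2CCC([C@H](C)CCCOC(C)=O)=C[C@H]21 | intermediate
11 | 10′-hydroxy derivative of 10 (epimers) | C=C1C(=O)O[C@H]2CC(O)C([C@H](C)CCCOC(C)=O)=C[C@H]21 | intermediate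
12 | 10′-oxo enone | C=C1C(=O)O[C@H]2CC(=O)C([C@H](C)CCCOC(C)=O)=C[C@H]21 | intermediate
13 | 1-acetoxy-10-hydroxy-1,10-seco-eudesma-5,11(13)-dien-12,8-olide (4R,7S,8S,10R) | C=C1C(=O)O[C@H]2C[C@@](C)(O)C([C@H](C)CCCOC(C)=O)=C[C@H]21 | intermediate
14 | cyclohepta-1,3-diene | C1=CC=CCCC1 | starting material
15 | 6,7-dioxabicyclo[3.2.2]non-8-ene (meso) | C1CC2OOC(C1)C=C2 | intermediate
16 | (R)-4-hydroxycyclohept-2-en-1-one | O=C1C=C[C@H](O)CCC1 | intermediate
17 | (R)-4-(tert-butyldimethylsilyloxy)cyclohept-2-en-1-one | O=C1C=C[C@H](O[Si](C)(C)C(C)(C)C)CCC1 | intermediate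
18 | ethynyltrimethylsilane | C#C[Si](C)(C)C | starting material
19 | (3S,4R)-4-(TBSO)-3-[(trimethylsilyl)ethynyl]cycloheptan-1-one | O=C1C[C@@H](C#C[Si](C)(C)C)[C@H](O[Si](C)(C)C(C)(C)C)CCC1 | intermediate
20 | kinetic trimethylsilyl enol ether of 19 | C[Si](C)(C)OC1=CCC[C@@H](O[Si](C)(C)C(C)(C)C)[C@H](C#C[Si](C)(C)C)C1 | intermediate
21 | (5R,6S)-5-(TBSO)-6-[(trimethylsilyl)ethynyl]cyclohept-2-en-1-one | O=C1C=CC[C@@H](O[Si](C)(C)C(C)(C)C)[C@H](C#C[Si](C)(C)C)C1 | intermediate
22 | acrolein | C=CC=O | starting material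
23 | lithium enolate after methyl transfer | [Li+].[O-]C1=C[C@H](C)C[C@@H](O[Si](C)(C)C(C)(C)C)[C@H](C#C[Si](C)(C)C)C1 | intermediate
24 | anti aldol (2R,3R,5R,6S,1′R) | O=C1[C@@H]([C@H](O)C=C)[C@H](C)C[C@@H](O[Si](C)(C)C(C)(C)C)[C@H](C#C[Si](C)(C)C)C1 | intermediate
25 | ethynyl diol ketone | O=C1[C@@H]([C@H](O)C=C)[C@H](C)C[C@@H](O)[C@H](C#C)C1 | intermediate
26 | trans-fused α-methylene lactone ketone | C=C1C(=O)O[C@@H]2C[C@@H](C)[C@H]([C@H](O)C=C)C(=O)C[C@@H]12 | intermediate
27 | isopropenyl adduct diol (C5 epimers) | C=C1C(=O)O[C@@H]2C[C@@H](C)[C@H]([C@H](O)C=C)C(O)(C(C)=C)C[C@@H]12 | intermediate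
28 | tertiary carbinol acetate (C5 epimers) | C=C1C(=O)O[C@@H]2C[C@@H](C)[C@H]([C@H](OC(C)=O)C=C)C(O)(C(C)=C)C[C@@H]12 | intermediate
29 | 2-acetoxy-5-hydroxyguaia-3,11(13)-dien-12,8-olide (C5 epimers) | C=C1C(=O)O[C@@H]2C[C@@H](C)[C@@H]3[C@H](OC(C)=O)C=C(C)C3(O)C[C@@H]12 | intermediate
30 | (2R,7S,8R,10R)-2-acetoxyguaia-1(5),3,11(13)-trien-12,8-olide | C=C1C(=O)O[C@@H]2C[C@@H](C)C3=C(C[C@@H]12)C(C)=C[C@H]3OC(C)=O | intermediate
31 | CNP0257312.1 | C=C1C(=O)O[C@@H]2C[C@@H](C)[C@]34C[C@]5(C(=O)O[C@H]6C[C@@](C)(O)C([C@H](C)CCCOC(C)=O)=C[C@H]65)[C@H](C(C)=C3C[C@@H]12)[C@H]4OC(C)=O | target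

## Step count and risk
Total step count: 17. Longest linear sequence: 10 (steps 8–17).

The three steps most likely to fail are 17, 5 and 15.

**Step 17.** The risks are self-dimerisation of 30 through its own methylidene lactone, a 1,5-hydrogen shift of the acetoxy diene, and the wrong regiochemistry.
- The fallback sets out from 29 and comes back to the route at 31.
- Thiophenol and Et3N add to the methylidene lactone of 29 to give the sulfide carbinol F5, which removes the competing dienophile.
- Burgess dehydration gives the sulfide diene F6 in the flask.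
- F6 is combined with 13 under 1.0 GPa at room temperature to give the sulfide adduct F7.
- NaIO4 oxidises F7 to the sulfoxide F8.
- Warming F8 in toluene over CaCO3 eliminates the sulfoxide and regenerates the methylidene lactone of 31.

**Step 5.** The terminal ynoate may oligomerise, or the s-trans ester may refuse to cyclise.
- The fallback sets out from 7 and comes back to the route at 10.
- Compound 7 is esterified with 2-bromoacrylic acid (DCC, DMAP) to give the 2-bromoacrylate F1.
- An intramolecular Heck reaction (Pd(OAc)2, PPh3, Ag2CO3, MeCN, 60 °C) starts from a defined vinyl–palladium bond at C11′.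
- It closes the same cis-fused ring and ends with the same syn β-hydride elimination of C5′–H.

**Step 15.** The organocerium reagent may attack the methylidene lactone.
- The fallback sets out from 24 and comes back to the route at 29, building the carbocycle before the lactone.
- Isopropenylcerium addition to 24 and in situ acetylation give the bis-silyl carbinol acetate F2.
- Ring-closing metathesis gives the hydroazulene F3, with the hindered silyl alkyne left untouched.
- Buffered n-Bu4NF gives the ethynyl diol F4.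
- PdCl2/thiourea/CO cyclocarbonylation of F4 gives 29.

## Further compounds
F1 | step 5 | (1S,4R)-4-[(2R)-5-acetoxypentan-2-yl]cyclohex-2-en-1-yl 2-bromoacrylate | C=C(Br)C(=O)O[C@H]1CC[C@H]([C@H](C)CCCOC(C)=O)C=C1
F2 | step 15 | bis-silyl isopropenyl carbinol acetate (C5 epimers) | OC1(C(C)=C)[C@@H]([C@H](OC(C)=O)C=C)[C@H](C)C[C@@H](O[Si](C)(C)C(C)(C)C)[C@H](C#C[Si](C)(C)C)C1
F3 | step 15 | bis-silyl hydroazulene carbinol acetate | CC1=C[C@@H](OC(C)=O)[C@H]2[C@H](C)C[C@@H](O[Si](C)(C)C(C)(C)C)[C@H](C#C[Si](C)(C)C)CC12O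
F4 | step 15 | ethynyl diol hydroazulene acetate | CC1=C[C@@H](OC(C)=O)[C@H]2[C@H](C)C[C@@H](O)[C@H](C#C)CC12O
F5 | step 17 | 13-phenylthio adduct of 29 | c1ccccc1SCC1C(=O)O[C@@H]2C[C@@H](C)[C@@H]3[C@H](OC(C)=O)C=C(C)C3(O)C[C@@H]12
F6 | step 17 | 13-phenylthio acetoxy diene | c1ccccc1SCC1C(=O)O[C@@H]2C[C@@H](C)C3=C(C[C@@H]12)C(C)=C[C@H]3OC(C)=O
F7 | step 17 | 13-phenylthio Diels–Alder adduct | c1ccccc1SCC1C(=O)O[C@@H]2C[C@@H](C)[C@]34C[C@]5(C(=O)O[C@H]6C[C@@](C)(O)C([C@H](C)CCCOC(C)=O)=C[C@H]65)[C@H](C(C)=C3C[C@@H]12)[C@H]4OC(C)=O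
F8 | step 17 | 13-phenylsulfinyl Diels–Alder adduct | O=S(CC1C(=O)O[C@@H]2C[C@@H](C)[C@]34C[C@]5(C(=O)O[C@H]6C[C@@](C)(O)C([C@H](C)CCCOC(C)=O)=C[C@H]65)[C@H](C(C)=C3C[C@@H]12)[C@H]4OC(C)=O)c1ccccc1
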